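The chromone is traced back to its benzene ring (C4a, C5, C6, C7, C8, C8a), which carries oxygen on alternate carbons (C5, C7, C8a) and the acyl chain on C4a, the mark of a folded pentaketide. Everything rests on the C4a–C8a bond: a Claisen closure in which the C4a enolate of a linear C40 chain attacks its terminal ester and delivers ring A in one operation, with C5 already a methyl ether so that only O8a can later close the pyranone and place the methyl group on C8. The precursor is a 2-methyl-β-keto ester carrying two methyl enol ethers, at C5 and at the future C2.

Key step: step 7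

Remarks
- Stereochemistry: the target has no stereocentre and no stereogenic double bond, so it is one achiral compound. The methyl-bearing carbon of the open-chain intermediates is racemic and becomes an arene carbon in the key step.
- Numbering: chromone numbering (O1, C2, C3, C4, C4a, C5–C8, C8a) is used for the corresponding atoms of all open-chain compounds.
- Chain length: the C2 substituent is hentriacontyl (31 carbons). Dotriacontanoic acid supplies C2 plus this chain, and Meldrum's acid supplies C3 and C4.
- Precursor design: the side-chain 1,3-diketone is carried as its methyl enol ether on the future C2. A free diketone would make C3 the most acidic carbon of the chain. From there, aldol closure onto C7 or O-cyclisation onto C5 (a γ-pyrone) could compete with the C4a carbanion. The enol ether removes both paths and later serves as the leaving group when the pyranone closes.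
- Handling: the C32–C40 compounds are waxy, so they are run at 0 °C or above with THF or toluene present.

Step 1
Reactants: 1 methyl (E)-3-methoxybut-2-enoate
Product: 2 (E)-3-methoxybut-2-enoic acid
Conditions: KOH, MeOH–H2O, 60 °C; then aq. HCl to pH 3, 0 °C
Reagents that add atoms: potassium hydroxide, [K+].[OH-]
Why: Saponification (BAc2 ester hydrolysis) touches only the ester carbonyl of this vinylogous carbonate, and brief acidification in the cold frees the acid before the enol ether can hydrolyse; the E geometry is not involved.

Step 2
Reactants: 2 (E)-3-methoxybut-2-enoic acid; 3 methyl propanoate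
Product: 5 methyl (2RS,4E)-5-methoxy-2-methyl-3-oxohex-4-enoate, via (E)-3-methoxybut-2-enoyl chloride 4 (not isolated)
Conditions: (COCl)2, DMF (cat.), CH2Cl2, 0 °C → rt, evaporate; 3 (2.2 equiv), LDA (2.2 equiv), THF, −78 °C, then 4; aq. NH4Cl
Reagents that add atoms: none
Why: Crossed Claisen-type C-acylation of a lithium ester enolate by an acid chloride at −78 °C; the second equivalent of enolate deprotonates the β-keto ester as it forms, which stops double acylation, the E enol ether is not touched, and the new methyl-bearing centre (future C8) is racemic and labile, which is of no account because it becomes an arene carbon.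

Step 3
Reactants: 6 dotriacontanoic acid; 7 Meldrum's acid (2,2-dimethyl-1,3-dioxane-4,6-dione)
Product: 9 5-(1-hydroxydotriacontylidene)-2,2-dimethyl-1,3-dioxane-4,6-dione, via dotriacontanoyl chloride 8 (not isolated)
Conditions: (COCl)2, DMF (cat.), toluene, 50 °C, evaporate; 7, pyridine, CH2Cl2, 0 °C → rt
Reagents that add atoms: none
Why: C-Acylation of Meldrum's acid (a carbon acid of pKa about 5) by the acid chloride with pyridine gives the fully enolised acyl Meldrum's acid, a stable crystalline acylketene precursor that adds the two carbons C3 and C4.

Step 4
Reactants: 9 5-(1-hydroxydotriacontylidene)-2,2-dimethyl-1,3-dioxane-4,6-dione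
Product: 10 N-methoxy-N-methyl-3-oxotetratriacontanamide
Conditions: MeNH(OMe)·HCl, Et3N, toluene, 90 °C
Reagents that add atoms: N,O-dimethylhydroxylamine hydrochloride, CNOC.Cl
Why: Thermolysis of the acyl Meldrum's acid expels acetone and CO2 and the acylketene so formed is captured by the hydroxylamine nitrogen (aminolysis of an acyl Meldrum's acid), giving the β-keto Weinreb amide without any strong base.

Step 5
Reactants: 10 N-methoxy-N-methyl-3-oxotetratriacontanamide
Product: 11 (2E)-N,3-dimethoxy-N-methyltetratriacont-2-enamide
Conditions: HC(OMe)3, H2SO4 (cat.), toluene, 60 °C, then strip MeOH at 90 °C; K2CO3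
Reagents that add atoms: trimethyl orthoformate, COC(OC)OC
Why: Acid-catalysed ketalisation of the ketone by the orthoester followed by loss of methanol gives the conjugated β-methoxy enamide (the enol etherification by which 3-methoxycrotonates are made from acetoacetates), the E isomer being the expected thermodynamic one; its geometry is of no account because this carbon becomes C2 of the pyranone.

Step 6
Reactants: 5 methyl (2RS,4E)-5-methoxy-2-methyl-3-oxohex-4-enoate; 11 (2E)-N,3-dimethoxy-N-methyltetratriacont-2-enamide
Product: 12 methyl (2RS,4E,8E)-5,9-dimethoxy-2-methyl-3,7-dioxotetraconta-4,8-dienoate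
Conditions: 5 (1.5 equiv), LDA (3.0 equiv), THF, −78 → 0 °C; 11, THF, 0 °C → rt; aq. NH4Cl
Reagents that add atoms: none
Why: The first equivalent of LDA gives the β-keto ester enolate and the second removes a proton from the methyl group on the enol ether carbon, so that the terminal carbon of this dianion (future C4a), the last site deprotonated and the least hindered, adds to the Weinreb amide (acylation of a β-keto ester dianion), whose chelated tetrahedral adduct releases the C4 ketone only on work-up.

Step 7
Reactants: 12 methyl (2RS,4E,8E)-5,9-dimethoxy-2-methyl-3,7-dioxotetraconta-4,8-dienoate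
Product: 13 (2E)-1-(2,4-dihydroxy-6-methoxy-3-methylphenyl)-3-methoxytetratriacont-2-en-1-one
Conditions: Mg(OMe)2 (4 equiv), MeOH–THF, 65 °C; cold aq. NH4Cl
Reagents that add atoms: none
Why: Magnesium methoxide reversibly deprotonates C4a, the one methylene that lies between a ketone (C4) and an enol ether carbon (C5) conjugated to the C7 carbonyl, and this dienolate adds to the ester carbonyl C8a; loss of methoxide and enolisation of the resulting cyclohexadienone at C4a and C8 give the arene, which makes the closure irreversible. The closest known reaction type is the biomimetic Claisen (Dieckmann-type) cyclisation of 3,5,7-tricarbonyl esters to acylphloroglucinols with magnesium methoxide. Ring A closes 6-exo-trig with the E enol ether C5=C6 inside the forming ring, where it already holds C4a and C7 cis; should base isomerise that double bond through the dienolate, the isomers stay in equilibrium and only the cis-folded one closes. No stereocentre is created and the racemic C8 centre becomes sp2. The selectivity needed is Claisen over aldol closure and over chain cleavage: C3 is a vinyl CH inside the second enol ether and so is neither a carbon nucleophile nor the source of a γ-pyrone, C4 and C7 are both deactivated vinylogous ester carbonyls, an aldol from the methyl-bearing C8 onto C4 gives a crowded adduct that cannot aromatise and reverts, and Mg2+ chelation of the dicarbonyl termini slows retro-Claisen attack by methoxide. The product is held as its chelated magnesium phenoxide, which keeps the β-methoxy enone side chain intact until the mild work-up.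

Step 8
Reactants: 13 (2E)-1-(2,4-dihydroxy-6-methoxy-3-methylphenyl)-3-methoxytetratriacont-2-en-1-one
Product: 14 2-hentriacontyl-7-hydroxy-5-methoxy-8-methyl-4H-chromen-4-one
Conditions: TsOH·H2O (0.2 equiv), toluene, 80 °C
Reagents that add atoms: none
Why: Acid-catalysed addition–elimination (6-endo oxa-Michael addition of the C8a hydroxyl to the protonated β-methoxy enone, then loss of methanol) closes the pyranone, and because O5 is a methyl ether only O8a can do so, which fixes the methyl group on C8; any material that had already closed or had hydrolysed to the 1,3-diketone in the work-up of step 7 converges on 14 here.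

Step 9
Reactants: 14 2-hentriacontyl-7-hydroxy-5-methoxy-8-methyl-4H-chromen-4-one
Product: 15 2-hentriacontyl-5,7-dihydroxy-8-methyl-4H-chromen-4-one
Conditions: BCl3 (3 equiv), CH2Cl2, 0 °C → rt; then MeOH/H2O
Reagents that add atoms: none
Why: Chelation-assisted Lewis acid demethylation: BCl3 bridges the C4 carbonyl and the peri C5 methoxy oxygen and chloride removes that methyl group, while the mild temperature leaves the pyranone closed, so that no Wessely–Moser shift of the methyl group from C8 to C6 can take place.

Compound list
1 | methyl (E)-3-methoxybut-2-enoate | CO/C(C)=C/C(=O)OC | starting material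
2 | (E)-3-methoxybut-2-enoic acid | CO/C(C)=C/C(=O)O | intermediate
3 | methyl propanoate | CCC(=O)OC | starting material
4 | (E)-3-methoxybut-2-enoyl chloride | CO/C(C)=C/C(=O)Cl | intermediate (not isolated)
5 | methyl (2RS,4E)-5-methoxy-2-methyl-3-oxohex-4-enoate (racemic) | CO/C(C)=C/C(=O)C(C)C(=O)OC | intermediate
6 | dotriacontanoic acid | CCCCCCCCCCCCCCCCCCCCCCCCCCCCCCCC(=O)O | starting material
7 | Meldrum's acid (2,2-dimethyl-1,3-dioxane-4,6-dione) | CC1(C)OC(=O)CC(=O)O1 | starting material
8 | dotriacontanoyl chloride | CCCCCCCCCCCCCCCCCCCCCCCCCCCCCCCC(=O)Cl | intermediate (not isolated)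
9 | 5-(1-hydroxydotriacontylidene)-2,2-dimethyl-1,3-dioxane-4,6-dione | CCCCCCCCCCCCCCCCCCCCCCCCCCCCCCCC(O)=C1C(=O)OC(C)(C)OC1=O | intermediate
10 | N-methoxy-N-methyl-3-oxotetratriacontanamide | CCCCCCCCCCCCCCCCCCCCCCCCCCCCCCCC(=O)CC(=O)N(C)OC | intermediate
11 | (2E)-N,3-dimethoxy-N-methyltetratriacont-2-enamide | CCCCCCCCCCCCCCCCCCCCCCCCCCCCCCC/C(OC)=C\C(=O)N(C)OC | intermediate
12 | methyl (2RS,4E,8E)-5,9-dimethoxy-2-methyl-3,7-dioxotetraconta-4,8-dienoate (racemic; key-step precursor) | CCCCCCCCCCCCCCCCCCCCCCCCCCCCCCC/C(OC)=C\C(=O)C/C(OC)=C\C(=O)C(C)C(=O)OC | intermediate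
13 | (2E)-1-(2,4-dihydroxy-6-methoxy-3-methylphenyl)-3-methoxytetratriacont-2-en-1-one (key-step product) | CCCCCCCCCCCCCCCCCCCCCCCCCCCCCCC/C(OC)=C\C(=O)c1c(OC)cc(O)c(C)c1O | intermediate
14 | 2-hentriacontyl-7-hydroxy-5-methoxy-8-methyl-4H-chromen-4-one | CCCCCCCCCCCCCCCCCCCCCCCCCCCCCCCc1cc(=O)c2c(OC)cc(O)c(C)c2o1 | intermediate
15 | 2-hentriacontyl-5,7-dihydroxy-8-methyl-4H-chromen-4-one | CCCCCCCCCCCCCCCCCCCCCCCCCCCCCCCc1cc(=O)c2c(O)cc(O)c(C)c2o1 | target

Total step count: 9. Longest linear sequence: 7 steps (steps 3–9, from dotriacontanoic acid); the other branch (steps 1–2) joins at step 6.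

Steps most likely to fail

1. Step 7, the Claisen closure.
What may go wrong: the β-keto ester end sits largely as its enolised magnesium chelate and may accept the C4a carbanion only slowly. Cleavage of the chain by methoxide (retro-Claisen at C4 or C7) or reversible aldol closure from C8 could then overtake ring formation.
Fallback: ring A is brought in as an arene and the 1,3-diketone is made by acyl transfer. The fallback sets out from 6 by way of its chloride 8 and comes back to the route at 15. Chloride 8 acylates the phenolic hydroxyl of the known 1-(2-hydroxy-4,6-dimethoxy-3-methylphenyl)ethanone F1, an extra building block that would be bought or made separately (pyridine, DMAP, CH2Cl2). This gives 2-acetyl-3,5-dimethoxy-6-methylphenyl dotriacontanoate F2. A Baker–Venkataraman rearrangement (KOt-Bu, THF) moves the acyl group to the acetyl carbon and gives 1-(2-hydroxy-4,6-dimethoxy-3-methylphenyl)tetratriacontane-1,3-dione F3. TsOH in refluxing toluene cyclodehydrates F3 through its only free hydroxyl, which lies next to the methyl group, to 2-hentriacontyl-5,7-dimethoxy-8-methyl-4H-chromen-4-one F4. BBr3 (CH2Cl2, 0 °C → rt) then cleaves both methyl ethers to 15.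

2. Step 6, the dianion acylation.
What may go wrong: proton transfer from the allylic methylene of 11 to the dianion instead of addition, attack through the internal carbon of the dianion instead of its terminus, or hydrolysis of an enol ether during work-up.
Fallback: aldol addition followed by oxidation replaces the acylation. It sets out from 11 and 5 and comes back at 12. DIBAL-H (THF, −40 °C) reduces 11 to (2E)-3-methoxytetratriacont-2-enal F5. The dianion of 5 (LDA, THF) adds through its terminal carbon to this aldehyde, the mode best established for such alkoxy dienolates. The adduct is methyl (4E,8E)-7-hydroxy-5,9-dimethoxy-2-methyl-3-oxotetraconta-4,8-dienoate F6. MnO2 or buffered Dess–Martin periodinane oxidises the allylic alcohol to 12.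

3. Step 5, the enol ether formation.
What may go wrong: ketalisation of the waxy, partly enolised β-keto amide stalls, or the dimethyl ketal fails to lose methanol and reverts to 10 on work-up.
Fallback: the side-chain diketone is left unprotected. It sets out from 10 and 5 and comes back at 14. The lithium enolate of 10 (LiHMDS, THF) is added to the dianion of 5 and acylates its terminal carbon, giving methyl (4E)-5-methoxy-2-methyl-3,7,9-trioxotetracont-4-enoate F7. Magnesium methoxide as in step 7 closes ring A to 1-(2,4-dihydroxy-6-methoxy-3-methylphenyl)tetratriacontane-1,3-dione F8. In this series the Claisen closure has to win against aldol closure from the diketone carbon, which is why it is not the main line. TsOH in toluene with removal of water cyclodehydrates F8 through O8a to 14.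

Further compounds
F1 | step 7 | 1-(2-hydroxy-4,6-dimethoxy-3-methylphenyl)ethanone (brought in) | CC(=O)c1c(O)c(C)c(OC)cc1OC
F2 | step 7 | 2-acetyl-3,5-dimethoxy-6-methylphenyl dotriacontanoate | CCCCCCCCCCCCCCCCCCCCCCCCCCCCCCCC(=O)Oc1c(C)c(OC)cc(OC)c1C(C)=O
F3 | step 7 | 1-(2-hydroxy-4,6-dimethoxy-3-methylphenyl)tetratriacontane-1,3-dione | CCCCCCCCCCCCCCCCCCCCCCCCCCCCCCCC(=O)CC(=O)c1c(OC)cc(OC)c(C)c1O
F4 | step 7 | 2-hentriacontyl-5,7-dimethoxy-8-methyl-4H-chromen-4-one | CCCCCCCCCCCCCCCCCCCCCCCCCCCCCCCc1cc(=O)c2c(OC)cc(OC)c(C)c2o1
F5 | step 6 | (2E)-3-methoxytetratriacont-2-enal | CCCCCCCCCCCCCCCCCCCCCCCCCCCCCCC/C(OC)=C\C=O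
F6 | step 6 | methyl (4E,8E)-7-hydroxy-5,9-dimethoxy-2-methyl-3-oxotetraconta-4,8-dienoate | CCCCCCCCCCCCCCCCCCCCCCCCCCCCCCC/C(OC)=C\C(O)C/C(OC)=C\C(=O)C(C)C(=O)OC
F7 | step 5 | methyl (4E)-5-methoxy-2-methyl-3,7,9-trioxotetracont-4-enoate | CCCCCCCCCCCCCCCCCCCCCCCCCCCCCCCC(=O)CC(=O)C/C(OC)=C\C(=O)C(C)C(=O)OC
F8 | step 5 | 1-(2,4-dihydroxy-6-methoxy-3-methylphenyl)tetratriacontane-1,3-dione | CCCCCCCCCCCCCCCCCCCCCCCCCCCCCCCC(=O)CC(=O)c1c(OC)cc(O)c(C)c1O
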